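The target is cut through pyran ring A at the two bonds that join quinolone A to the carbons it bridges: C3–Ca (Ca is the CH carrying the isobutenyl group) and O4–Cb (Cb is the ring-fusion OCH beside CMe2). Ca and Cb stand in a 1,3-relationship through Cc, the ring-fusion CH attached to quinolone B, so they correspond to the β-carbon and the carbonyl carbon of an alkylidene ketone in ring B. A single organocatalytic Michael addition–hemiketalisation of 4-hydroxy-1-methylquinolin-2-one with the prenylidene pyranoquinoline-3,5-dione closes ring A, sets Ca by catalyst control and lets Cc equilibrate; silane reduction of the hemiketal then gives the target.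

Key step: step 5

Labels: ring A is the pyran that contains C3 and O4 of quinolone A together with Ca, Cc and Cb; ring B is the 2,2-dimethylpyran fused to quinolone B. Read from the SMILES, the target is (Ca R, Cb S, Cc S): the hydrogens on Cb and Cc are cis (rings A and B cis-fused) and the isobutenyl group on Ca is trans to quinolone B on Cc.

Remarks on the structures: no connectivity error was found. The alkylidene ketone 9 is named here as its 4Z isomer (vinyl group on the ketone side), which is what its SMILES shows; the E isomer would press the vinyl group against the C5 carbonyl. Hemiketal 11 has the same three descriptors as the target, with OH where the target has H on Cb.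

Assumption: the quinine-derived squaramide is taken to give the R configuration at Ca; the sense of induction has to be confirmed on 11, and the quinidine-derived pseudoenantiomer is the mirror-image catalyst.

Step 1
Reactants: 1 4-hydroxy-1-methylquinolin-2(1H)-one; 2 3-methylbut-2-enal (prenal)
Product: 4 N-methylflindersine (2,2,6-trimethyl-2,6-dihydro-5H-pyrano[3,2-c]quinolin-5-one), via oxatriene 3 (not isolated)
Conditions: 2 (1.5 equiv), pyridine, 115 °C
Reagents that add atoms: none
Why: Knoevenagel condensation at C3 of the vinylogous acid 1 with prenal gives the 1-oxatriene 3, which closes at once by oxa-6π electrocyclisation to the 2H-pyran, the standard prenal annulation of cyclic 1,3-dicarbonyl compounds; no stereocentre is formed.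

Step 2
Reactants: 4 N-methylflindersine
Product: 5 N-methylflindersine 3,4-epoxide (racemic; used crude)
Conditions: dimethyldioxirane (1.3 equiv), acetone/CH2Cl2, 0 °C; evaporate
Reagents that add atoms: dimethyldioxirane, CC1(C)OO1
Why: Dioxirane epoxidation: the pyran C3–C4 alkene is the only electron-rich isolated alkene (the quinolone C=C is part of a vinylogous carbamate) and the neutral, acid-free oxidant leaves the acid-labile benzylic epoxide intact; the two new centres are racemic and are removed in step 3.

Step 3
Reactants: 5 N-methylflindersine 3,4-epoxide
Product: 6 2,2,6-trimethyl-2H-pyrano[3,2-c]quinoline-3,5(4H,6H)-dione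
Conditions: BF3·OEt2 (0.3 equiv), CH2Cl2, −78 → 0 °C
Reagents that add atoms: none
Why: Meinwald rearrangement: the Lewis acid opens the epoxide at C4, where the cation is stabilised through the C4a=C10b–O enol ether, and a 1,2-hydride shift from C3 gives the 3-ketone, as established for 2,2-dimethylchromene oxides; no stereocentre remains.

Step 4
Reactants: 6 2,2,6-trimethyl-2H-pyrano[3,2-c]quinoline-3,5(4H,6H)-dione; 2 3-methylbut-2-enal
Product: 9 (4Z)-2,2,6-trimethyl-4-(3-methylbut-2-en-1-ylidene)-2H-pyrano[3,2-c]quinoline-3,5(4H,6H)-dione, via aldol adduct 7 (not isolated), via mesylate 8 (not isolated)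
Conditions: LiN(SiMe3)2 (1.1 equiv), THF, −78 °C; 2 (1.3 equiv), −78 °C; then MsCl (1.5 equiv), Et3N (4 equiv), −78 → 23 °C
Reagents that add atoms: none
Why: Directed aldol condensation: C4 is the only enolisable position (C2 is quaternary), its lithium enolate adds 1,2 to prenal, and mesylation followed by E1cB elimination gives the cross-conjugated dienone, expected as the Z isomer for the steric reason given above; the alkene geometry is erased in step 5.

Step 5
Reactants: 1 4-hydroxy-1-methylquinolin-2(1H)-one; 9 (4Z)-dienone
Product: 11 hemiketal (Ca R, Cb S, Cc S; OH on Cb cis to H on Cc; isobutenyl trans to quinolone B), via open keto adduct 10 (not isolated)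
Conditions: 1 (1.2 equiv), quinine-derived squaramide [3-(3,5-bis(trifluoromethyl)anilino)-4-(9-deoxy-epi-quinin-9-ylamino)cyclobut-3-ene-1,2-dione] (10 mol %), CH2Cl2, 23 °C
Reagents that add atoms: none
Why: The tertiary amine of the catalyst deprotonates 1 and holds the quinolonate as an ion pair while the squaramide N–H bonds bind the ketone oxygen of 9, so C3 of the quinolonate adds to the β-carbon Ca, the ring B enol ketonises to 10, and the 4-OH of quinolone A then adds to the Cb carbonyl. The closest known reaction type is the bifunctional-organocatalyst Michael addition–hemiketalisation of 4-hydroxycoumarins and 4-hydroxyquinolinones with enones (the warfarin-type annulation). Ring A closes by 6-exo-trig attack of oxygen on the Cb carbonyl. Ca is set by the catalyst in the C–C bond-forming step; Cc, which is α to the ketone in 10, epimerises through the enol and should settle trans to the isobutenyl group, the arrangement with the fewest clashes against the two quinolone carbonyl groups; the hemiketal centre Cb equilibrates to the cis-fused anomer and is planarised again in step 6. The step needs 1,4- and not 1,6-addition and C- and not O-alkylation: the δ-carbon is a fully substituted alkene terminus carrying two methyl groups, C3 of the quinolonate is its soft nucleophilic site, and hemiketal closure pulls the reversible addition forward.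

Step 6
Reactants: 11 hemiketal
Product: 12 target (Ca R, Cb S, Cc S)
Conditions: Et3SiH (5 equiv), BF3·OEt2 (3 equiv), CH2Cl2, −40 → 0 °C
Reagents that add atoms: none
Why: Ionic (silane) reduction of a hemiketal: BF3 ionises the tertiary hemiketal to the ring-fusion oxocarbenium ion and Et3SiH transfers hydride to Cb, expected on the face that carries the Cc hydrogen (Cb S, cis fusion) because that path lets ring B relax with Ca pseudoaxial whereas the opposite face leads to a trans-fused system that holds both Ca and the isobutenyl group against the quinolone carbonyl groups; a Lewis acid at low temperature spares the isobutenyl alkene.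

Compound list
1 | 4-hydroxy-1-methylquinolin-2(1H)-one | Cn1c(=O)cc(O)c2ccccc12 | starting material
2 | 3-methylbut-2-enal (prenal) | CC(C)=CC=O | starting material
3 | 1-methyl-3-(3-methylbut-2-en-1-ylidene)quinoline-2,4(1H,3H)-dione (oxatriene; not isolated, step 1) | CC(C)=CC=C1C(=O)c2ccccc2N(C)C1=O | intermediate
4 | N-methylflindersine, 2,2,6-trimethyl-2,6-dihydro-5H-pyrano[3,2-c]quinolin-5-one | CC1(C)C=Cc2c(O1)c1ccccc1n(C)c2=O | intermediate
5 | N-methylflindersine 3,4-epoxide (racemic) | CC1(C)Oc2c(c(=O)n(C)c3ccccc23)C2OC12 | intermediate
6 | 2,2,6-trimethyl-2H-pyrano[3,2-c]quinoline-3,5(4H,6H)-dione | CC1(C)Oc2c(CC1=O)c(=O)n(C)c1ccccc21 | intermediate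
7 | 4-(1-hydroxy-3-methylbut-2-en-1-yl)-2,2,6-trimethyl-2H-pyrano[3,2-c]quinoline-3,5(4H,6H)-dione (aldol adduct, as its lithium alkoxide, diastereomer mixture; not isolated, step 4) | CC(C)=CC(O)C1C(=O)C(C)(C)Oc2c1c(=O)n(C)c1ccccc21 | intermediate
8 | methanesulfonate of 7 (not isolated, step 4) | CC(C)=CC(OS(C)(=O)=O)C1C(=O)C(C)(C)Oc2c1c(=O)n(C)c1ccccc21 | intermediate
9 | (4Z)-2,2,6-trimethyl-4-(3-methylbut-2-en-1-ylidene)-2H-pyrano[3,2-c]quinoline-3,5(4H,6H)-dione | CC(C)=C/C=C1\C(=O)C(C)(C)Oc2c1c(=O)n(C)c1ccccc21 | intermediate
10 | 4-[(1R)-1-(4-hydroxy-1-methyl-2-oxo-1,2-dihydroquinolin-3-yl)-3-methylbut-2-en-1-yl]-2,2,6-trimethyl-2H-pyrano[3,2-c]quinoline-3,5(4H,6H)-dione (open keto adduct, interconverting C4 epimers; not isolated, step 5) | CC(C)=C[C@@H](c1c(O)c2ccccc2n(C)c1=O)C1C(=O)C(C)(C)Oc2c1c(=O)n(C)c1ccccc21 | intermediate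
11 | hemiketal: rings A and B cis-fused; Cb carries OH (cis to H on Cc), O4 of quinolone A, CMe2 and Cc; Ca carries 2-methylprop-1-enyl trans to quinolone B; (Ca R, Cb S, Cc S) | CC(C)=C[C@H]1c2c(c3ccccc3n(C)c2=O)O[C@@]2(O)[C@@H]1c1c(c3ccccc3n(C)c1=O)OC2(C)C | intermediate
12 | CNP0107253.2: as 11 with H in place of OH on Cb; H on Cb and Cc cis, isobutenyl on Ca trans to quinolone B; (Ca R, Cb S, Cc S) | CC(C)=C[C@H]1c2c(c3ccccc3n(C)c2=O)O[C@H]2[C@@H]1c1c(c3ccccc3n(C)c1=O)OC2(C)C | target

Total step count: 6
Longest linear sequence: 6 steps (1 → 4 → 5 → 6 → 9 → 11 → 12); compound 1 enters a second time in step 5.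

Steps most likely to fail

Step 5. The conjugate addition may be slow or reversible, because the enone α-carbon is fully substituted and the carbonyl sits beside a quaternary centre. Dienone 9 may rest in its electrocyclised 2H-pyran form; that closure reopens thermally and should only slow the reaction. Enantiofacial discrimination at Ca may be weak or inverted, epimerisation at Cc may be incomplete, and the hemiketal may dehydrate on acidic silica. The fallback replaces asymmetric catalysis by resolution. Setting out from 1 and 9, the same annulation is run under plain thermodynamic control with DABCO (20 mol %) in toluene at 60 °C. This should give the racemic hemiketal, that is 11 together with its mirror image, the ent-hemiketal F1. Preparative SFC on an immobilised amylose carbamate phase separates the two, and the route is rejoined at 11.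

Step 6. This is the stereochemically least certain step outside the key step. Hydride may instead be delivered along the axial trajectory of ring B, anti to the Cc hydrogen, which would give the trans-fused epimer at Cb; that is the usual course for an unbiased ring-fusion oxocarbenium ion. The cation may also lose the Cc proton and scramble Cc, and acid may reduce or cyclise the isobutenyl alkene. The fallback fixes Cb by ketone reduction and closes ring A with retention, through the former ketone oxygen. Setting out from 11, NaBH4 in MeOH/THF at −20 °C reduces the open keto tautomer. Hydride should attack anti to the pseudoaxial Ca substituent (Felkin–Anh, axial attack), giving the hydroxy quinolinone F2 with H on Cb cis to H on Cc. TsCl and Et3N in CH2Cl2 at 0 °C sulfonylate only the acidic 4-OH of quinolone A, giving the tosylate F3. NaH in THF (0 → 23 °C) then makes the Cb alkoxide displace the tosylate at C4 of quinolone A by addition–elimination, with retention at Cb, and the route is rejoined at 12.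

Step 4. The lithium aldolate may revert by retro-aldol cleavage before it is mesylated, elimination may be incomplete, and the dienone may oligomerise by conjugate addition. The fallback builds the alkylidene carbon first and adds the alkenyl group second. Setting out from 6, condensation with N,N-dimethylformamide dimethyl acetal in toluene at 90 °C gives the enaminone F4. 2-Methylprop-1-enylmagnesium bromide (Me2C=CHMgBr) in THF at −40 °C then adds in conjugate fashion and expels dimethylamine, and the route is rejoined at 9.

Further compounds
F1 | step 5 | ent-hemiketal (mirror image of 11; Ca S, Cb R, Cc R) | CC(C)=C[C@@H]1c2c(c3ccccc3n(C)c2=O)O[C@]2(O)[C@H]1c1c(c3ccccc3n(C)c1=O)OC2(C)C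
F2 | step 6 | (3S,4S)-3-hydroxy-4-[(1R)-1-(4-hydroxy-1-methyl-2-oxo-1,2-dihydroquinolin-3-yl)-3-methylbut-2-en-1-yl]-2,2,6-trimethyl-3,4-dihydro-2H-pyrano[3,2-c]quinolin-5(6H)-one | CC(C)=C[C@@H](c1c(O)c2ccccc2n(C)c1=O)[C@H]1c2c(c3ccccc3n(C)c2=O)OC(C)(C)[C@H]1O
F3 | step 6 | 4-O-(4-methylbenzenesulfonate) of F2 on quinolone A | CC(C)=C[C@@H](c1c(OS(=O)(=O)c3ccc(C)cc3)c2ccccc2n(C)c1=O)[C@H]1c2c(c3ccccc3n(C)c2=O)OC(C)(C)[C@H]1O
F4 | step 4 | 4-[(dimethylamino)methylidene]-2,2,6-trimethyl-2H-pyrano[3,2-c]quinoline-3,5(4H,6H)-dione | CN(C)C=C1C(=O)C(C)(C)Oc2c1c(=O)n(C)c1ccccc21
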